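The plan rests on cutting the bond between C3, the indane methylene, and C6 of the chroman (ring A). C6 is the free CH that lies ortho to the methoxy group, para to the pyran oxygen O1, and next to C5, which carries cyclobutane carbon C7b. In one operation acid equilibrates the formyl-bearing carbon C2a, the cis epimer alone closes the cyclopentane by attack of C6 on the aldehyde, and Et3SiH then takes the resulting benzylic cation down to CH2. The precursor is an all-trans 2,2-dimethyl-3,4-diarylcyclobutanecarbaldehyde made by an enantioselective crossed [2+2] photocycloaddition. It carries ring A as a free chroman-4-one and the catechol as its dipivalate.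

Key step: step 11

Assumption: the Δ form of the rhodium complex in step 8 is taken to give 14. If the first cycloadduct proves to be its mirror image, the Λ form is used and nothing else changes.

Locants: C1 (bears ring B), C2 (CMe2), C2a and C7b (ring-fusion carbons) and C3 (CH2) refer to the cyclobuta[a]indene part. O1 to C8a are chroman locants for ring A and the pyran ring.

Design choices:
- **C4 stays a free ketone.**
  - This peri-shielded, doubly oxygen-conjugated carbonyl resists acetalisation.
  - An acetal there would ionise at once in the acid of step 11 and be opened reductively by the silane.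
  - The N,O-chelating acylimidazole outcompetes the ketone for the Lewis acid in step 8.
- **The catechol is a dipivalate.**
  - No alkoxymethyl or benzyl cation can then be released beside the nucleophilic ring A.
  - In the dominant trans aldehyde the formyl group lies on the same face as ring B (1,3-cis across the cyclobutane). An electron-rich ring B could trap it as a bridged benzobicyclo[3.1.1]heptene, and the acyloxy groups switch ring B off.
  - The esters fall in the final hydride step.
- **C8 is about as activated as C6.** It cannot be reached within the molecule, but it is the reason for high dilution in step 11.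
- **The aldehyde is reached through a thioester.** An imidazolyl ketone is not reducible directly to an aldehyde, and the thioester route spares the C4 ketone.

Step 1
Reactants: 1 phloroglucinol; 2 3-methylbut-2-enoic acid
Product: 3 5,7-dihydroxy-2,2-dimethylchroman-4-one
Conditions: P2O5/MeSO3H (1:10 w/w), 70 °C
Reagents that add atoms: none
Why: Friedel–Crafts acylation of the symmetrical, highly activated arene followed by intramolecular oxa-Michael addition of an ortho hydroxyl to the enone should close the chromanone, and the symmetry of 1 excludes regioisomers.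

Step 2
Reactants: 3 5,7-dihydroxy-2,2-dimethylchroman-4-one
Product: 4 5-hydroxy-7-methoxy-2,2-dimethylchroman-4-one
Conditions: MeI (1.1 equiv), K2CO3 (1.1 equiv), acetone, rt to 40 °C
Reagents that add atoms: iodomethane, CI
Why: Williamson ether synthesis in which the 5-OH is held in a hydrogen bond to the C4 carbonyl, so that one equivalent of MeI should alkylate only the more acidic 7-OH.

Step 3
Reactants: 4 5-hydroxy-7-methoxy-2,2-dimethylchroman-4-one
Product: 5 7-methoxy-2,2-dimethyl-4-oxochroman-5-yl trifluoromethanesulfonate
Conditions: Tf2O, pyridine, CH2Cl2, 0 °C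
Reagents that add atoms: trifluoromethanesulfonic anhydride, O=S(=O)(OS(=O)(=O)C(F)(F)F)C(F)(F)F
Why: O-sulfonylation of the remaining phenol turns C5 into a cross-coupling site, the ketone and the aryl ethers being inert to these conditions.

Step 4
Reactants: 5 7-methoxy-2,2-dimethyl-4-oxochroman-5-yl trifluoromethanesulfonate
Product: 6 7-methoxy-2,2-dimethyl-4-oxochroman-5-carbaldehyde
Conditions: Pd(OAc)2 (5 mol%), dppp (5 mol%), CO (1 atm), Et3SiH (2 equiv), Et3N, DMF, 70 °C
Reagents that add atoms: carbon monoxide, [C-]#[O+]
Why: Palladium-catalysed reductive carbonylation (formylation) of an aryl triflate, in which zerovalent palladium adds to the C5–O bond activated by the ortho acyl group, CO inserts, and the silane transfers hydride to the acylpalladium species.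

Step 5
Reactants: 6 7-methoxy-2,2-dimethyl-4-oxochroman-5-carbaldehyde; 7 1-(1-methylimidazol-2-yl)ethan-1-one (2-acetyl-1-methylimidazole)
Product: 8 (E)-7-methoxy-2,2-dimethyl-5-[3-(1-methylimidazol-2-yl)-3-oxoprop-1-enyl]chroman-4-one
Conditions: KOH (0.2 equiv), EtOH, 0 °C to rt
Reagents that add atoms: none
Why: Claisen–Schmidt condensation in which only 7 offers an unhindered, acidified methyl ketone, the neopentyl C3 methylene of 6 cannot reach the formyl carbon for geometric reasons, and E1cB dehydration should give the E enone.

Step 6
Reactants: 9 3,4-dihydroxybenzaldehyde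
Product: 10 4-formyl-1,2-phenylene bis(2,2-dimethylpropanoate)
Conditions: PivCl (2.3 equiv), Et3N, DMAP (cat.), CH2Cl2, 0 °C to rt
Reagents that add atoms: pivaloyl chloride, CC(C)(C)C(=O)Cl
Why: Simple O-acylation of both phenols installs acid-stable, electron-withdrawing and hindered esters.

Step 7
Reactants: 10 4-formyl-1,2-phenylene bis(2,2-dimethylpropanoate); 11 isopropyltriphenylphosphonium iodide
Product: 13 4-(2-methylprop-1-enyl)-1,2-phenylene bis(2,2-dimethylpropanoate), via isopropylidene ylide 12 (not isolated)
Conditions: 11 (1.1 equiv), n-BuLi (1.05 equiv), THF, 0 °C; then 10, −78 °C to rt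
Reagents that add atoms: none
Why: Wittig olefination in which the non-stabilised ylide should add to the aldehyde at −78 °C far faster than to the hindered pivalates, and no alkene geometry arises because the new terminus carries two methyl groups.

Step 8
Reactants: 8 (E)-cinnamoyl imidazole of ring A; 13 4-(2-methylprop-1-enyl)-1,2-phenylene bis(2,2-dimethylpropanoate)
Product: 14 [(1R,3S,4S)-3-[3,4-bis(pivaloyloxy)phenyl]-4-(7-methoxy-2,2-dimethyl-4-oxochroman-5-yl)-2,2-dimethylcyclobutyl](1-methylimidazol-2-yl)methanone (all-trans: acyl trans to ring A, ring A trans to ring B)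
Conditions: Δ-[Rh(L)2(MeCN)2]PF6 (4 mol%; L = C,N-cyclometalated 5-tert-butyl-2-phenylbenzothiazole, C17H16NS), 13 (3 equiv), acetone, blue LEDs (about 450 nm), rt, N2
Reagents that add atoms: none
Why: Visible-light [2+2] photocycloaddition of an N,O-chelated α,β-unsaturated 2-acylimidazole on a chiral-at-metal Lewis acid, in which only the bound enone absorbs, its electrophilic α-carbon bonds to the nucleophilic CMe2 terminus of 13 to leave two benzylic radicals that pair as C7b–C1 (head-to-head), the triplet 1,4-diradical closes to the least crowded all-trans array, and the ligand sphere blocks one enone face and so sets the absolute configuration at C2a, C7b and C1.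

Step 9
Reactants: 14 all-trans cyclobutyl imidazolyl ketone
Product: 16 S-ethyl (1R,3S,4S)-3-[3,4-bis(pivaloyloxy)phenyl]-4-(7-methoxy-2,2-dimethyl-4-oxochroman-5-yl)-2,2-dimethylcyclobutane-1-carbothioate, via acylimidazolium triflate 15 (not isolated)
Conditions: MeOTf (1.1 equiv), 4 Å MS, CH2Cl2, rt; then EtSH (2 equiv), iPr2NEt (1.5 equiv), 0 °C
Reagents that add atoms: ethanethiol, CCS; methyl trifluoromethanesulfonate, COS(=O)(=O)C(F)(F)F (its methyl group and triflate ion appear only in 15)
Why: N-methylation turns the imidazolyl ketone into an acyl azolium ion, and nucleophilic acyl substitution by the thiol expels the carbene as its imidazolium salt without touching the C4 ketone, the hindered pivalates or the already most stable trans configuration at C2a.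

Step 10
Reactants: 16 S-ethyl thioester
Product: 17 (1R,3S,4S)-3-[3,4-bis(pivaloyloxy)phenyl]-4-(7-methoxy-2,2-dimethyl-4-oxochroman-5-yl)-2,2-dimethylcyclobutane-1-carbaldehyde (formyl trans to ring A)
Conditions: Et3SiH (3 equiv), Pd/C (10 mol% Pd), acetone, rt
Reagents that add atoms: none
Why: Fukuyama reduction, in which zerovalent palladium inserts into the C–S bond and the silane intercepts the acylpalladium species, should stop at the aldehyde and leave the aryl ketone, the esters and the three stereocentres unchanged.

Step 11
Reactants: 17 trans cyclobutanecarbaldehyde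
Product: 20 cyclobuta[a]indene-fused 7-methoxy-2,2-dimethylchroman-4-one dipivalate (C1 S, C2a S, C7b R; cis ring fusion, ring B on the face of the fusion hydrogens), via cis aldehyde 18 (not isolated), via indanol 19 (not isolated)
Conditions: TFA/CH2Cl2 (1:2), 0.005 M, 25 to 40 °C until 17 is consumed; then 0 °C, Et3SiH (1.5 equiv)
Reagents that add atoms: none
Why: TFA reversibly enolises 17 (exocyclic enol at C2a), so the favoured trans aldehyde stays in equilibrium with the minor cis epimer 18, the only species whose protonated formyl carbon can reach ring A. C6 attacks that carbon, rearomatisation gives indanol 19, 19 ionises to a benzylic cation stabilised by the ortho OMe and the para O1, and Et3SiH delivers hydride to it, which is the known intramolecular Friedel–Crafts hydroxyalkylation of 3-arylpropanals joined to ionic hydrogenation of a benzylic alcohol. The cyclopentane (C3, C2a, C7b, C5, C6) closes 5-exo-trig at the carbonyl carbon, with the C5–C6 arene bond inside the new ring. C2a is the only new stereocentre and is controlled by C7b, because the benzo-fused bicyclo[3.2.0]heptane can form only cis-fused, so the equilibrium is drained through 18 while C7b and C1, which carry no acidic hydrogen, keep their configuration. Site selectivity rests on the substrate: the two-atom tether from C5 reaches C6 but not the similarly activated C8 (whose intermolecular attack is held back by high dilution), and ring B, which faces the formyl group of 17, is made inert by its two acyloxy groups. Chemoselectivity of the hydride rests on timing and stoichiometry, since the silane is added only after 17 is consumed, cold and in slight excess, so that neither the aldehyde nor the electron-rich, peri-shielded C4 ketone competes with the cation.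

Step 12
Reactants: 20 cyclobuta[a]indene chromanone dipivalate
Product: 22 target chromene catechol CNP0207533.1 (C1 S, C2a S, C7b R), via chromanol catechol 21 (not isolated)
Conditions: LiAlH4 (excess), THF, 0 °C to rt, N2; then 2 M HCl to pH 1, rt
Reagents that add atoms: none
Why: Hydride reduction of the C4 ketone and reductive cleavage of both aryl pivalates, followed by E1 dehydration of the chromanol through a C4 cation stabilised by the para OMe and the ortho O1, should give the 2,2-dimethylchromene, the C4 carbinol configuration being irrelevant and the three cyclobutane stereocentres lying away from every reacting site.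

Compound list
1 | phloroglucinol | Oc1cc(O)cc(O)c1 | starting material
2 | 3-methylbut-2-enoic acid | CC(C)=CC(O)=O | starting material
3 | 5,7-dihydroxy-2,2-dimethylchroman-4-one | CC1(C)CC(=O)c2c(O)cc(O)cc2O1 | intermediate
4 | 5-hydroxy-7-methoxy-2,2-dimethylchroman-4-one | CC1(C)CC(=O)c2c(O)cc(OC)cc2O1 | intermediate
5 | 7-methoxy-2,2-dimethyl-4-oxochroman-5-yl trifluoromethanesulfonate | CC1(C)CC(=O)c2c(OS(=O)(=O)C(F)(F)F)cc(OC)cc2O1 | intermediate
6 | 7-methoxy-2,2-dimethyl-4-oxochroman-5-carbaldehyde | CC1(C)CC(=O)c2c(C=O)cc(OC)cc2O1 | intermediate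
7 | 1-(1-methylimidazol-2-yl)ethan-1-one | CC(=O)c1nccn1C | starting material
8 | (E)-7-methoxy-2,2-dimethyl-5-[3-(1-methylimidazol-2-yl)-3-oxoprop-1-enyl]chroman-4-one | Cn1ccnc1C(=O)/C=C/c1cc(OC)cc2OC(C)(C)CC(=O)c12 | intermediate
9 | 3,4-dihydroxybenzaldehyde | O=Cc1ccc(O)c(O)c1 | starting material
10 | 4-formyl-1,2-phenylene bis(2,2-dimethylpropanoate) | O=Cc1ccc(OC(=O)C(C)(C)C)c(OC(=O)C(C)(C)C)c1 | intermediate
11 | isopropyltriphenylphosphonium iodide | CC(C)[P+](c1ccccc1)(c1ccccc1)c1ccccc1.[I-] | starting material
12 | isopropylidenetriphenylphosphorane (not isolated) | CC(C)=P(c1ccccc1)(c1ccccc1)c1ccccc1 | intermediate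
13 | 4-(2-methylprop-1-enyl)-1,2-phenylene bis(2,2-dimethylpropanoate) | CC(C)=Cc1ccc(OC(=O)C(C)(C)C)c(OC(=O)C(C)(C)C)c1 | intermediate
14 | all-trans (1R,3S,4S) cyclobutyl 1-methylimidazol-2-yl ketone | Cn1ccnc1C(=O)[C@@H]1[C@@H](c2cc(OC)cc3OC(C)(C)CC(=O)c23)[C@H](c2ccc(OC(=O)C(C)(C)C)c(OC(=O)C(C)(C)C)c2)C1(C)C | intermediate
15 | 2-acyl-1,3-dimethylimidazolium triflate of 14 (not isolated) | C[n+]1ccn(C)c1C(=O)[C@@H]1[C@@H](c2cc(OC)cc3OC(C)(C)CC(=O)c23)[C@H](c2ccc(OC(=O)C(C)(C)C)c(OC(=O)C(C)(C)C)c2)C1(C)C.[O-]S(=O)(=O)C(F)(F)F | intermediate
16 | S-ethyl (1R,3S,4S)-cyclobutane-1-carbothioate | CCSC(=O)[C@@H]1[C@@H](c2cc(OC)cc3OC(C)(C)CC(=O)c23)[C@H](c2ccc(OC(=O)C(C)(C)C)c(OC(=O)C(C)(C)C)c2)C1(C)C | intermediate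
17 | (1R,3S,4S)-cyclobutane-1-carbaldehyde, formyl trans to ring A (key-step precursor) | O=C[C@@H]1[C@@H](c2cc(OC)cc3OC(C)(C)CC(=O)c23)[C@H](c2ccc(OC(=O)C(C)(C)C)c(OC(=O)C(C)(C)C)c2)C1(C)C | intermediate
18 | (1S,3S,4S)-cyclobutane-1-carbaldehyde, formyl cis to ring A (not isolated) | O=C[C@H]1[C@@H](c2cc(OC)cc3OC(C)(C)CC(=O)c23)[C@H](c2ccc(OC(=O)C(C)(C)C)c(OC(=O)C(C)(C)C)c2)C1(C)C | intermediate
19 | C3 indanol of the cyclobuta[a]indene chromanone, C3 epimers, other centres as in 20 (not isolated) | COc1cc2c(c3c1C(O)[C@H]1[C@@H]3[C@H](c3ccc(OC(=O)C(C)(C)C)c(OC(=O)C(C)(C)C)c3)C1(C)C)C(=O)CC(C)(C)O2 | intermediate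
20 | cyclobuta[a]indene-fused chromanone dipivalate (key-step product; C1 S, C2a S, C7b R) | COc1cc2c(c3c1C[C@H]1[C@@H]3[C@H](c3ccc(OC(=O)C(C)(C)C)c(OC(=O)C(C)(C)C)c3)C1(C)C)C(=O)CC(C)(C)O2 | intermediate
21 | C4 chromanol with free catechol, C4 epimers (not isolated) | COc1cc2c(c3c1C[C@H]1[C@@H]3[C@H](c3ccc(O)c(O)c3)C1(C)C)C(O)CC(C)(C)O2 | intermediate
22 | CNP0207533.1 | COc1cc2c(c3c1C[C@H]1[C@@H]3[C@H](c3ccc(O)c(O)c3)C1(C)C)C=CC(C)(C)O2 | target

Total step count: 12. Longest linear sequence: 10 steps (steps 1–5 and 8–12, from phloroglucinol).

Steps most likely to fail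

1. **Step 11.**
   - What may go wrong: enolisation at the hindered C2a may be slower than intermolecular condensation of the aldehyde, or of the benzylic cation, with C8 of a second molecule, so that oligomerisation outruns ring closure. Protonation of the C4 carbonyl in strong acid also lowers the nucleophilicity of ring A.
   - Fallback: it sets out from 17 and moves both epimerisation and activation to amine chemistry. Compound 17 is warmed with pyrrolidine and TFA (about 1.5 equiv each, 4 Å MS, 1,2-dichloroethane, 60 °C).
   - Iminium/enamine interconversion should scramble C2a quickly at an acidity that leaves the C4 ketone unprotonated. The cis iminium ion is then captured by C6 in an intramolecular Mannich-type closure, giving the C3-pyrrolidinyl cyclobuta[a]indene chromanone dipivalate F1.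
   - Hydrogenolysis of the only benzylic C–N bond (H2, Pd(OH)2/C, MeOH/AcOH, rt) brings the route back at 20.

2. **Step 8.**
   - What may go wrong: poor facial selectivity with the twisted, ortho-acylated cinnamoyl group; slow bond formation at the fully substituted alkene carbon, which would erode the head-to-head orientation; or E/Z isomerisation acting as an energy sink.
   - Fallback: it sets out from 8 and 13 and gives up asymmetric catalysis. Triplet sensitisation of the protonated cinnamoyl imidazole (Ru(bpy)3(PF6)2, 2.5 mol%, p-TsOH, MeCN, blue LEDs, rt) should give the racemic all-trans cycloadduct F2.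
   - Its enantiomers are separated by preparative chromatography on a chiral stationary phase, and the route is rejoined at 14 at the cost of half the material.

3. **Step 4.**
   - What may go wrong: premature hydride transfer to the arylpalladium species (loss of the triflate to a C5–H arene), or slow CO insertion beside the peri carbonyl.
   - Fallback: it sets out from 5 and builds the formyl carbon by C–C coupling and cleavage. Suzuki–Miyaura coupling with potassium vinyltrifluoroborate (PdCl2(dppf), Et3N, n-PrOH, 80 °C) gives 7-methoxy-2,2-dimethyl-5-vinylchroman-4-one F3.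
   - Lemieux–Johnson cleavage (OsO4 cat., NaIO4, 2,6-lutidine, dioxane/H2O, rt) returns to 6.

Further compounds
F1 | step 11 | C3-pyrrolidinyl cyclobuta[a]indene chromanone dipivalate (C3 epimers) | COc1cc2c(c3c1C(N4CCCC4)[C@H]5[C@@H]3[C@H](c6ccc(OC(=O)C(C)(C)C)c(OC(=O)C(C)(C)C)c6)C5(C)C)C(=O)CC(C)(C)O2
F2 | step 8 | racemic all-trans cycloadduct (14 plus its mirror image) | Cn1ccnc1C(=O)[C@@H]1[C@@H](c2cc(OC)cc3OC(C)(C)CC(=O)c23)[C@H](c2ccc(OC(=O)C(C)(C)C)c(OC(=O)C(C)(C)C)c2)C1(C)C.Cn1ccnc1C(=O)[C@H]1[C@H](c2cc(OC)cc3OC(C)(C)CC(=O)c23)[C@@H](c2ccc(OC(=O)C(C)(C)C)c(OC(=O)C(C)(C)C)c2)C1(C)C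
F3 | step 4 | 7-methoxy-2,2-dimethyl-5-vinylchroman-4-one | C=Cc1cc(OC)cc2OC(C)(C)CC(=O)c12
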